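The plan rests on one bond, the aryl ether O–C8. It ties ketal carbon C1′ to ring B and completes the six-membered 1,3-dioxin (C1′–O–C8–C8a–C1–O) of the 2,8-dioxabicyclo[3.2.1]octane core. This bond is cut last, back to a C8 bromide and a C1′ lactol hydroxyl, with the ketone half still saturated and C4′ masked as a dioxolane.
The lactol (five-membered ring C1–O–C1′–C8a′–C8′) comes from oxidation of a diol. The C1–C8′ bond of that diol comes from adding a C8′ aryllithium to the C1 ketone of a bromo epoxy tetralone, anti to the oxirane.
Both halves derive from one tetralone (4), made from 4-(3-methoxyphenyl)butanoic acid by para bromination, ortho chlorination and Friedel–Crafts closure ortho to the methoxy group.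
Alcohol half: naphthol, quinone monoketal, CBS reduction (sets C4), anti epoxidation while C1 is still a ketal (a 4-silyloxynaphthalen-1(4H)-one would tautomerise to a naphthol), then ketone release. Ketone half: ketalisation, benzylic oxidation, reduction.
Ring order: carbocycles C and D, first oxirane, five-membered lactol ring, 1,3-dioxin (key step), then the C2′=C3′ enone, the second oxirane and deprotection.

Key step: step 18

Numbering:
- Alcohol half: C1 (quaternary carbinol), C2/C3 (oxirane), C4 (carbinol). Ring B is C4a, C5 (O), C6 (Cl), C7, C8 (O), C8a. Its carbocycle is ring D.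
- Ketone half: C1′ (ketal), C2′/C3′ (oxirane), C4′ (ketone). Ring A is C4a′, C5′ (O), C6′ (Cl), C7′, C8′ (bonded to C1), C8a′. Its carbocycle is ring C.
- Mapping from the systematic locants of tetralone 4: C1 becomes C4 or C4′, C4 becomes C1 or C1′, C5 (Br) becomes C8 or C8′, C7 (Cl) becomes C6 or C6′, and C8 (O) becomes C5 or C5′.

Remark: alcohol 20 is used as the racemate. Its carbinol centre (C1′) is erased in step 17, so diol 22 is carried as a pair of C1′ epimers.

Step 1
Reactants: 1 4-(3-methoxyphenyl)butanoic acid
Product: 2 4-(2-bromo-5-methoxyphenyl)butanoic acid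
Conditions: NBS, MeCN, 0 °C → rt
Reagents that add atoms: N-bromosuccinimide, O=C1CCC(=O)N1Br
Why: Electrophilic aromatic bromination, in which the methoxy group directs to its para position (also ortho to the chain) and NBS in MeCN should stop at the monobromide.

Step 2
Reactants: 2 4-(2-bromo-5-methoxyphenyl)butanoic acid
Product: 3 4-(2-bromo-4-chloro-5-methoxyphenyl)butanoic acid
Conditions: NCS, TFA (cat.), MeCN, 50 °C
Reagents that add atoms: N-chlorosuccinimide, O=C1CCC(=O)N1Cl
Why: Electrophilic aromatic chlorination, in which the para site is blocked and chlorine should enter the open ortho position (para to the chain) rather than the site squeezed between methoxy group and chain.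

Step 3
Reactants: 3 4-(2-bromo-4-chloro-5-methoxyphenyl)butanoic acid
Product: 4 5-bromo-7-chloro-8-methoxy-3,4-dihydronaphthalen-1(2H)-one
Conditions: Eaton's reagent (P2O5 in MeSO3H), 50 °C
Reagents that add atoms: none
Why: Intramolecular Friedel–Crafts acylation at the only free carbon next to the chain, which is activated by the ortho methoxy group, closes the six-membered carbocycle with the halogen pattern already fixed.

Step 4
Reactants: 4 5-bromo-7-chloro-8-methoxy-3,4-dihydronaphthalen-1(2H)-one
Product: 5 5-bromo-7-chloro-8-hydroxy-3,4-dihydronaphthalen-1(2H)-one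
Conditions: BCl3, CH2Cl2, −78 → 0 °C; H2O
Reagents that add atoms: none
Why: Chelation-assisted Lewis acid ether cleavage, in which BCl3 bridges the ketone and the peri methoxy oxygen so that the methyl group is lost under mild conditions.

Step 5
Reactants: 5 5-bromo-7-chloro-8-hydroxy-3,4-dihydronaphthalen-1(2H)-one
Product: 6 5-bromo-7-chloro-8-(methoxymethoxy)-3,4-dihydronaphthalen-1(2H)-one
Conditions: NaH, MOMCl, DMF, 0 °C
Reagents that add atoms: chloromethyl methyl ether, COCCl
Why: Williamson-type O-alkylation of the phenoxide, the most acidic site, gives a base-stable acetal that tolerates organolithium, carbonate and peroxide chemistry later.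

Step 6
Reactants: 6 5-bromo-7-chloro-8-(methoxymethoxy)-3,4-dihydronaphthalen-1(2H)-one
Product: 9 5-bromo-7-chloro-8-(methoxymethoxy)naphthalen-1-ol, via lithium enolate 7 (not isolated), via 4H-naphthalenone tautomer 8 (not isolated)
Conditions: LiN(SiMe3)2, THF, −78 °C; then N-tert-butylbenzenesulfinimidoyl chloride, −78 °C → rt
Reagents that add atoms: none
Why: Mukaiyama dehydrogenation, in which the enolate attacks sulfur, syn elimination gives the cross-conjugated ketone, and this tautomerises at once to the aromatic naphthol under acid-free conditions that spare the MOM ether.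

Step 7
Reactants: 9 5-bromo-7-chloro-8-(methoxymethoxy)naphthalen-1-ol
Product: 11 5-bromo-7-chloro-4,4-dimethoxy-8-(methoxymethoxy)naphthalen-1(4H)-one (quinone monoketal; ketone = C4; ketal = C1), via 4-methoxynaphthol 10 (not isolated)
Conditions: PhI(OAc)2 (2.2 equiv), MeOH, 0 °C → rt
Reagents that add atoms: methanol, CO
Why: Twofold oxidative dearomatisation by trivalent iodine, in which methanol adds para to the naphthol oxygen, the adduct rearomatises and is oxidised again, so the ketone ends up peri to the MOM ether and the ketal peri to bromine.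

Step 8
Reactants: 11 quinone monoketal
Product: 12 (1R)-5-bromo-7-chloro-4,4-dimethoxy-8-(methoxymethoxy)-1,4-dihydronaphthalen-1-ol (C4 carbinol)
Conditions: (S)-Me-CBS oxazaborolidine [(3aS)-1-methyl-3,3-diphenyltetrahydro-1H,3H-pyrrolo[1,2-c][1,3,2]oxazaborole] (20 mol %), catecholborane, toluene, −78 °C; MeOH, aq. NaHCO3
Reagents that add atoms: none
Why: Corey–Bakshi–Shibata reduction sets C4: the peri-substituted aryl flank acts as the large group and the vinyl CH as the small one, as with 1-tetralone, so the (S)-catalyst should give the (R)-alcohol, while catecholborane leaves the ring alkene alone and the basic work-up avoids acid-triggered loss of methanol and aromatisation.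

Step 9
Reactants: 12 C4 carbinol
Product: 13 tert-butyl{[(1R)-5-bromo-7-chloro-4,4-dimethoxy-8-(methoxymethoxy)-1,4-dihydronaphthalen-1-yl]oxy}dimethylsilane
Conditions: TBSCl, imidazole, DMAP (cat.), DMF, rt → 35 °C
Reagents that add atoms: tert-butyldimethylsilyl chloride, CC(C)(C)[Si](C)(C)Cl
Why: Base-mediated silylation does not touch the stereocentre or the acid-labile allylic ketal and installs the bulky group that will steer the epoxidation.

Step 10
Reactants: 13 silyl ether
Product: 14 (2R,3S,4S)-8-bromo-6-chloro-2,3-epoxy-1,1-dimethoxy-5-(methoxymethoxy)-4-(tert-butyldimethylsilyloxy)-1,2,3,4-tetrahydronaphthalene (oxirane anti to OTBS)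
Conditions: dimethyldioxirane, acetone–CH2Cl2, 0 °C → rt
Reagents that add atoms: dimethyldioxirane, CC1(C)OO1
Why: Concerted dioxirane epoxidation under neutral conditions, in which peri strain with the C5 MOM ether holds the silyloxy group pseudoaxial so that oxygen is delivered to the opposite face and sets C2 and C3 anti to C4–O, while the C1 ketal excludes any enone that could tautomerise to a naphthol.

Step 11
Reactants: 14 epoxy ketal
Product: 15 (2R,3S,4S)-8-bromo-6-chloro-2,3-epoxy-5-(methoxymethoxy)-4-(tert-butyldimethylsilyloxy)-3,4-dihydronaphthalen-1(2H)-one (bromo epoxy tetralone)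
Conditions: PPTS, acetone–H2O, 50 °C
Reagents that add atoms: water, O
Why: Acid-catalysed ketal hydrolysis, in which a benzylic dimethyl ketal ionises far faster than an aryl formaldehyde acetal or a hindered secondary silyl ether even when slowed by the neighbouring oxirane, and the oxirane, flanked by two oxygenated carbons, resists weak acid.

Step 12
Reactants: 4 5-bromo-7-chloro-8-methoxy-3,4-dihydronaphthalen-1(2H)-one
Product: 16 5′-bromo-7′-chloro-8′-methoxy-3′,4′-dihydro-2′H-spiro[1,3-dioxolane-2,1′-naphthalene]
Conditions: HOCH2CH2OH, TsOH·H2O (cat.), toluene, reflux, Dean–Stark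
Reagents that add atoms: ethylene glycol, OCCO
Why: Acid-catalysed ketalisation with azeotropic removal of water, run on the methyl ether because an aryl MOM ether peri to the ketone would not survive these conditions.

Step 13
Reactants: 16 methoxy ketal
Product: 18 5′-bromo-7′-chloro-8′-(methoxymethoxy)-3′,4′-dihydro-2′H-spiro[1,3-dioxolane-2,1′-naphthalene], via sodium phenoxide 17 (not isolated)
Conditions: NaSEt, DMF, 110 °C; cool to 0 °C, then MOMCl
Reagents that add atoms: chloromethyl methyl ether, COCCl
Why: SN2 demethylation of the twisted, doubly ortho-substituted aryl methyl ether by thiolate followed by Williamson trapping in the same flask, so the ketal never meets a free peri phenol, and the arene carries no activating group for substitution at bromine or chlorine.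

Step 14
Reactants: 18 MOM ketal
Product: 19 8-bromo-6-chloro-4,4-(ethylenedioxy)-5-(methoxymethoxy)-3,4-dihydronaphthalen-1(2H)-one (C1′ ketone, C4′ dioxolane)
Conditions: dirhodium tetrakis(caprolactamate) Rh2(cap)4 (1 mol %), t-BuOOH, NaHCO3, ClCH2CH2Cl, 40 °C
Reagents that add atoms: tert-butyl hydroperoxide, CC(C)(C)OO
Why: Metal-catalysed radical benzylic C–H oxidation with an alkyl hydroperoxide, a reaction type established on tetralone ketals, is directed to the only benzylic methylene left in the molecule.

Step 15
Reactants: 19 keto ketal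
Product: 20 8-bromo-6-chloro-4,4-(ethylenedioxy)-5-(methoxymethoxy)-1,2,3,4-tetrahydronaphthalen-1-ol (racemic C1′ carbinol)
Conditions: NaBH4, MeOH–THF, 0 °C
Reagents that add atoms: none
Why: Borohydride reduction places C1′ at the alcohol level, a mask that is distinct from the C4′ dioxolane and can be removed later by oxidation without acid.

Step 16
Reactants: 20 bromo alcohol; 15 bromo epoxy tetralone
Product: 22 coupled diol (aryl on C1 anti to the oxirane; both C1′ carbinol epimers), via dilithio arene 21 (not isolated)
Conditions: 20, n-BuLi (2.05 equiv), THF, −78 °C; then 15, −78 → −40 °C; H2O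
Reagents that add atoms: none
Why: Deprotonation then bromine–lithium exchange gives an alkoxide-chelated aryllithium whose 1,2-addition to the non-enolisable ketone should occur on the face opposite the oxirane oxygen (steric and electrostatic repulsion), forming C1–C8′ and setting C1 with the tertiary hydroxyl syn to the epoxide.

Step 17
Reactants: 22 coupled diol
Product: 24 bromo lactol (epimer drawn: C1′ hydroxyl on the ring B side), via hydroxy ketone 23 (not isolated)
Conditions: Dess–Martin periodinane, pyridine, CH2Cl2, 0 °C → rt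
Reagents that add atoms: none
Why: Dess–Martin oxidation touches only the secondary benzylic alcohol, merges both C1′ epimers into one ketone, and the peri tertiary hydroxyl adds to it to close the five-membered lactol ring, which cannot be oxidised further.

Step 18
Reactants: 24 bromo lactol
Product: 25 protected cage with saturated ring C and C4′ dioxolane
Conditions: CuI (20 mol %), 3,4,7,8-tetramethyl-1,10-phenanthroline (40 mol %), Cs2CO3, 4 Å MS, toluene, 110 °C
Reagents that add atoms: none
Why: Carbonate removes the hemiketal proton, the phenanthroline-bound monovalent copper alkoxide inserts into the C8–Br bond to give a trivalent copper aryl alkoxide held in a seven-membered metallacycle, and reductive elimination forges O–C8. The closest known reaction type is the intramolecular Ullmann-type etherification of aryl halides with alcohols, which has also been applied to the anomeric O-arylation of lactols. The one ring closed is the six-membered 1,3-dioxin (C1′–O–C8–C8a–C1–O), formed by a tethered oxygen attacking an arene carbon that the quaternary C1 holds within reach. The new stereocentre C1′ is dictated by C1, since only the lactol epimer with its hydroxyl on the ring B side of the five-membered ring can span the gap, and the other epimer feeds into it through hydroxy ketone 23. The step needs bromide over chloride selectivity, secured by the much slower insertion of copper into aryl chlorides, and lactol over tertiary alkoxide selectivity, secured by ring size because arylation of the C1 alkoxide would give a four-membered ring. The oxirane should survive because the oxygens on C1 and C1′ lie on the same face as the oxirane oxygen and cannot reach the backside of C2.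

Step 19
Reactants: 25 protected cage
Product: 26 cage ketone (C4′ ketone, saturated C2′–C3′)
Conditions: PPTS, acetone–H2O, 55 °C
Reagents that add atoms: water, O
Why: Mild acid-catalysed ketal hydrolysis, in which the dioxolane ionises readily because the ortho oxygen of ring A stabilises the cation, whereas opening of the bicyclic C1′ ketal is reversed intramolecularly and the MOM and TBS ethers tolerate pyridinium acid.

Step 20
Reactants: 26 cage ketone
Product: 27 cage enone (C2′=C3′)
Conditions: IBX, DMSO–fluorobenzene, 70 °C
Reagents that add atoms: none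
Why: IBX-mediated α,β-dehydrogenation of an aryl alkyl ketone through its enol, which cannot lead to aromatisation because C1′ is fully substituted, and both phenols are still masked against oxidation.

Step 21
Reactants: 27 cage enone
Product: 28 protected bis-epoxide
Conditions: t-BuOOH, DBU, CH2Cl2, 0 °C → rt
Reagents that add atoms: tert-butyl hydroperoxide, CC(C)(C)OO
Why: Weitz–Scheffer nucleophilic epoxidation, in which the peroxide anion adds to C2′ on the open face that carries only the bridging oxygen, anti to the C1′–O–aryl bond and away from the overhanging ring B, so C2′ and C3′ are set with the oxirane syn to the bridging oxygen.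

Step 22
Reactants: 28 protected bis-epoxide
Product: 29 C4 silyl ether of the target (both phenols free)
Conditions: NaHSO4·SiO2, CH2Cl2, rt
Reagents that add atoms: none
Why: Heterogeneous acid cleavage that is selective for phenolic MOM ethers and uses a non-nucleophilic counterion, so the electron-poor keto oxirane and the oxirane flanked by two oxygenated carbons are offered no nucleophile.

Step 23
Reactants: 29 C4 silyl ether
Product: 30 target CNP0289684.3
Conditions: HF·pyridine, pyridine, THF, 0 °C → rt
Reagents that add atoms: none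
Why: Buffered fluoride desilylation releases the C4 alcohol without generating an alkoxide, which avoids Payne migration of the trans epoxy alcohol.

Compound list
1 | 4-(3-methoxyphenyl)butanoic acid | COc1cccc(CCCC(=O)O)c1 | starting material
2 | 4-(2-bromo-5-methoxyphenyl)butanoic acid | COc1ccc(Br)c(CCCC(=O)O)c1 | intermediate
3 | 4-(2-bromo-4-chloro-5-methoxyphenyl)butanoic acid | COc1c(Cl)cc(Br)c(CCCC(=O)O)c1 | intermediate
4 | 5-bromo-7-chloro-8-methoxy-3,4-dihydronaphthalen-1(2H)-one | COc1c(Cl)cc(Br)c2CCCC(=O)c12 | intermediate
5 | 5-bromo-7-chloro-8-hydroxy-3,4-dihydronaphthalen-1(2H)-one | Oc1c(Cl)cc(Br)c2CCCC(=O)c12 | intermediate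
6 | 5-bromo-7-chloro-8-(methoxymethoxy)-3,4-dihydronaphthalen-1(2H)-one | COCOc1c(Cl)cc(Br)c2CCCC(=O)c12 | intermediate
7 | lithium enolate of 6 | [Li]OC1=CCCc2c(Br)cc(Cl)c(OCOC)c12 | intermediate
8 | 5-bromo-7-chloro-8-(methoxymethoxy)naphthalen-1(4H)-one | O=C1C=CCc2c(Br)cc(Cl)c(OCOC)c12 | intermediate
9 | 5-bromo-7-chloro-8-(methoxymethoxy)naphthalen-1-ol | Oc1cccc2c(Br)cc(Cl)c(OCOC)c12 | intermediate
10 | 5-bromo-7-chloro-4-methoxy-8-(methoxymethoxy)naphthalen-1-ol | Oc1ccc(OC)c2c(Br)cc(Cl)c(OCOC)c12 | intermediate
11 | 5-bromo-7-chloro-4,4-dimethoxy-8-(methoxymethoxy)naphthalen-1(4H)-one | O=C1C=CC(OC)(OC)c2c(Br)cc(Cl)c(OCOC)c12 | intermediate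
12 | (1R)-5-bromo-7-chloro-4,4-dimethoxy-8-(methoxymethoxy)-1,4-dihydronaphthalen-1-ol | COC1(OC)C=C[C@@H](O)c2c(OCOC)c(Cl)cc(Br)c12 | intermediate
13 | TBS ether of 12 | COC1(OC)C=C[C@@H](O[Si](C)(C)C(C)(C)C)c2c(OCOC)c(Cl)cc(Br)c12 | intermediate
14 | (2R,3S,4S) epoxy dimethyl ketal, oxirane anti to OTBS | COC1(OC)[C@@H]3O[C@@H]3[C@@H](O[Si](C)(C)C(C)(C)C)c2c(OCOC)c(Cl)cc(Br)c12 | intermediate
15 | (2R,3S,4S) bromo epoxy tetralone | O=C1[C@@H]3O[C@@H]3[C@@H](O[Si](C)(C)C(C)(C)C)c2c(OCOC)c(Cl)cc(Br)c12 | intermediate
16 | dioxolane of 4 | COc1c(Cl)cc(Br)c2CCCC3(OCCO3)c12 | intermediate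
17 | sodium phenoxide from 16 | [Na+].[O-]c1c(Cl)cc(Br)c2CCCC3(OCCO3)c12 | intermediate
18 | MOM ether dioxolane | COCOc1c(Cl)cc(Br)c2CCCC3(OCCO3)c12 | intermediate
19 | C1′ ketone, C4′ dioxolane | COCOc1c(Cl)cc(Br)c2C(=O)CCC3(OCCO3)c12 | intermediate
20 | C1′ alcohol, C4′ dioxolane (racemic) | COCOc1c(Cl)cc(Br)c2C(O)CCC3(OCCO3)c12 | intermediate
21 | C8′-lithio C1′ lithium alkoxide | COCOc1c(Cl)cc([Li])c2C(O[Li])CCC3(OCCO3)c12 | intermediate
22 | coupled diol (C1′ epimers) | OC1CCC2(OCCO2)c3c(OCOC)c(Cl)cc(c13)[C@](O)(c4c(Br)cc(Cl)c(OCOC)c4[C@@H]5O[Si](C)(C)C(C)(C)C)[C@@H]6O[C@@H]65 | intermediate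
23 | hydroxy ketone (open form of 24) | O=C1CCC2(OCCO2)c3c(OCOC)c(Cl)cc(c13)[C@](O)(c4c(Br)cc(Cl)c(OCOC)c4[C@@H]5O[Si](C)(C)C(C)(C)C)[C@@H]6O[C@@H]65 | intermediate
24 | bromo lactol (reactive C1′ epimer drawn) | C12(OCCO2)c3c(OCOC)c(Cl)cc4c3[C@@](O)(CC1)O[C@@]4(c5c(Br)cc(Cl)c(OCOC)c5[C@@H]6O[Si](C)(C)C(C)(C)C)[C@@H]7O[C@@H]76 | intermediate
25 | protected cage, C4′ dioxolane | C12(OCCO2)c3c(OCOC)c(Cl)cc4c3[C@@]5(Oc6cc(Cl)c(OCOC)c7c6[C@]4(O5)[C@@H]8O[C@@H]8[C@H]7O[Si](C)(C)C(C)(C)C)CC1 | intermediate
26 | cage ketone | O=C1c2c(OCOC)c(Cl)cc3c2[C@@]2(Oc4cc(Cl)c(OCOC)c5c4[C@]3(O2)[C@@H]2O[C@@H]2[C@H]5O[Si](C)(C)C(C)(C)C)CC1 | intermediate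
27 | cage enone | O=C1c2c(OCOC)c(Cl)cc3c2[C@@]2(Oc4cc(Cl)c(OCOC)c5c4[C@]3(O2)[C@@H]2O[C@@H]2[C@H]5O[Si](C)(C)C(C)(C)C)C=C1 | intermediate
28 | protected bis-epoxide | O=C1c2c(OCOC)c(Cl)cc3c2[C@@]2(Oc4cc(Cl)c(OCOC)c5c4[C@]3(O2)[C@@H]2O[C@@H]2[C@H]5O[Si](C)(C)C(C)(C)C)[C@@H]2O[C@H]12 | intermediate
29 | C4 TBS ether of the target | O=C1c2c(O)c(Cl)cc3c2[C@@]2(Oc4cc(Cl)c(O)c5c4[C@]3(O2)[C@@H]2O[C@@H]2[C@H]5O[Si](C)(C)C(C)(C)C)[C@@H]2O[C@H]12 | intermediate
30 | CNP0289684.3 | O=C1c2c(O)c(Cl)cc3c2[C@@]2(Oc4cc(Cl)c(O)c5c4[C@]3(O2)[C@@H]2O[C@@H]2[C@H]5O)[C@@H]2O[C@H]12 | target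

Total step count: 23
Longest linear sequence: 19 steps (steps 1–11, then 16–23)

Steps most likely to fail

Step 18. Insertion of copper into a bromide ortho to a quaternary carbon may be slow, and a tertiary hemiketal alkoxide is a weak ligand. Prolonged heating could therefore lead to protodebromination or to base-induced degradation of the open hydroxy ketone form. The fallback sets out from 24.
- Miyaura borylation (Pd(dppf)Cl2, B2pin2, KOAc, dioxane, 90 °C) would replace the bromide and give the C8 pinacol boronate lactol F1.
- NaBO3·4H2O in THF–H2O would convert it into the C8 phenol lactol F2.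
- Catalytic PPTS with 4 Å molecular sieves in CH2Cl2 would then close the same dioxin ring by acid-catalysed dehydrative ketalisation, the phenol oxygen adding to the C1′ oxocarbenium ion on the only face it can reach.
- The route is rejoined at 25.

Step 16. Three things may go wrong. The aggregated dianion may add sluggishly to a ketone flanked by a peri bromine. Halogen–lithium scrambling with the C8 bromide of 15 may compete. The pseudoaxial silyl ether on the attack face may erode the facial selectivity. The fallback sets out from 20.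
- Silylation (TESCl, imidazole, DMF) would give the C1′ triethylsilyl ether F3.
- One equivalent of n-BuLi at −78 °C would give the monolithio arene F4.
- F4 is added to 15 precomplexed with LaCl3·2LiCl to raise the rate of carbonyl addition.
- The coupled triethylsilyl ether F5 is then desilylated selectively (HF·pyridine buffered with pyridine, 0 °C), and the route is rejoined at 22.

Step 22. Acid-mediated opening of either oxirane, or ionisation at the benzylic C4 position, may accompany acetal cleavage on the fully functionalised bis-epoxide. The fallback sets out from 27 and moves the acetal cleavage ahead of the second epoxidation.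
- NaHSO4·SiO2 in CH2Cl2 applied to the enone, which carries only the more robust oxirane, would give the bis-phenol enone F6.
- Nucleophilic epoxidation of the free phenol (t-BuOOH, 1,5,7-triazabicyclo[4.4.0]dec-5-ene, toluene, 0 °C → rt), a transformation known for peri-hydroxy naphthalenone ketals, would then deliver the oxirane on the same open face.
- The route is rejoined at 29.

Further compounds
F1 | step 18 | C8 pinacol boronate lactol | C12(OCCO2)c3c(OCOC)c(Cl)cc4c3[C@@](O)(CC1)O[C@@]4(c5c(B8OC(C)(C)C(C)(C)O8)cc(Cl)c(OCOC)c5[C@@H]6O[Si](C)(C)C(C)(C)C)[C@@H]7O[C@@H]76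
F2 | step 18 | C8 phenol lactol | C12(OCCO2)c3c(OCOC)c(Cl)cc4c3[C@@](O)(CC1)O[C@@]4(c5c(O)cc(Cl)c(OCOC)c5[C@@H]6O[Si](C)(C)C(C)(C)C)[C@@H]7O[C@@H]76
F3 | step 16 | C1′ triethylsilyl ether of 20 | COCOc1c(Cl)cc(Br)c2C(O[Si](CC)(CC)CC)CCC3(OCCO3)c12
F4 | step 16 | monolithio arene from F3 | COCOc1c(Cl)cc([Li])c2C(O[Si](CC)(CC)CC)CCC3(OCCO3)c12
F5 | step 16 | coupled triethylsilyl ether | CC[Si](CC)(CC)OC1CCC2(OCCO2)c3c(OCOC)c(Cl)cc(c13)[C@](O)(c4c(Br)cc(Cl)c(OCOC)c4[C@@H]5O[Si](C)(C)C(C)(C)C)[C@@H]6O[C@@H]65
F6 | step 22 | bis-phenol enone, C4 TBS ether | O=C1c2c(O)c(Cl)cc3c2[C@@]2(Oc4cc(Cl)c(O)c5c4[C@]3(O2)[C@@H]2O[C@@H]2[C@H]5O[Si](C)(C)C(C)(C)C)C=C1
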